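**Plan**

1. Retrosynthesis, helpers first: remove five O-benzyl groups and one bromine on ring B (hydrogenolysis), a phenylsulfonyl group on the bridge carbon next to ring B, and a carbonyl oxygen on the CH2 that links ring B to its 4-hydroxyphenyl ring.
2. Then cut two neighbouring bonds of ring B at once, bridge C–C(aryl) and C(aryl)–C(=O), to an aryne and a β-keto sulfone (C–C σ-bond insertion). Cut the keto sulfone at the CH–CH2 bond of the bridge to a ring-A benzyl bromide, and cut the two aryl–CH2 bonds of ring A to a 2,6-dibromobenzoate.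
3. Enabling feature: in ring B (the 1,2,4-trisubstituted phenol ring) the bridge CH2 and the CH2 of the 4-hydroxybenzyl group sit on adjacent ring carbons. The OH is para to the benzyl-bearing carbon, and the ring carbon on its far side is a CH that can carry a temporary bromine. These two adjacent carbons can therefore be the triple bond of an aryne, and the bromine beside it steers the addition.
4. Forward: no ring is built. Ring A is bought as a benzoate and dressed (O-benzylation, dibromination, double Negishi benzylation, ester to CH2Br). Ring B is bought as 4-(benzyloxy)phenol and made into a bromo silyl triflate. The chain is joined first by sulfone alkylation, then by the aryne insertion, which also delivers the aroyl group.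
5. Stereochemistry: the target has no stereocentre. The sulfone-bearing carbon is formed racemic and is erased on desulfonylation.

Key step: step 10

Remark: the four starting materials are taken as commercial; all intermediates with the sulfonyl-bearing stereocentre are handled as racemates.

**Route**

Step 1
Reactants: 1 4-(benzyloxy)phenol
Product: 2 4-(benzyloxy)-2,6-dibromophenol
Conditions: NBS (2.1 equiv), i-Pr2NH (cat.), CH2Cl2, 0 °C to rt
Reagents that add atoms: N-bromosuccinimide, O=C1CCC(=O)N1Br
Why: Electrophilic aromatic bromination (amine-catalysed ortho-bromination of phenols); the free OH is the stronger director and its para position is blocked, so both bromines should enter ortho to OH.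

Step 2
Reactants: 2 4-(benzyloxy)-2,6-dibromophenol
Product: 5 4-(benzyloxy)-2-bromo-6-(trimethylsilyl)phenyl trifluoromethanesulfonate, via silyl ether 3 (not isolated), via lithium phenoxide 4 (not isolated)
Conditions: HMDS, THF, reflux, then evaporate; n-BuLi (1.0 equiv), THF, −78 °C; Tf2O, −78 °C to rt
Reagents that add atoms: hexamethyldisilazane, C[Si](C)(C)N[Si](C)(C)C; trifluoromethanesulfonic anhydride, O=S(=O)(OS(=O)(=O)C(F)(F)F)C(F)(F)F
Why: O-silylation, Br/Li exchange, 1,3 O-to-C silyl shift (retro-Brook rearrangement) and O-triflation, the standard entry to 2-silylaryl triflate aryne precursors; the two bromines are equivalent, so only one product can form.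

Step 3
Reactants: 6 methyl 3-hydroxy-5-methoxybenzoate
Product: 7 methyl 3-(benzyloxy)-5-methoxybenzoate
Conditions: BnBr, K2CO3, DMF, rt
Reagents that add atoms: benzyl bromide, BrCc1ccccc1
Why: Williamson ether synthesis on the only free phenol.

Step 4
Reactants: 7 methyl 3-(benzyloxy)-5-methoxybenzoate
Product: 8 methyl 3-(benzyloxy)-2,6-dibromo-5-methoxybenzoate
Conditions: NBS (2.2 equiv), MeCN, rt to 50 °C
Reagents that add atoms: N-bromosuccinimide, O=C1CCC(=O)N1Br
Why: Electrophilic aromatic bromination; each bromine should enter para to one ether oxygen and ortho to the other, as in 3,5-dialkoxybenzoates, while the position between the two oxygens (para to neither) is the least reactive.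

Step 5
Reactants: 8 methyl 3-(benzyloxy)-2,6-dibromo-5-methoxybenzoate; 9 4-(benzyloxy)benzyl chloride (2.6 equiv)
Product: 11 methyl 3-(benzyloxy)-2,6-bis[4-(benzyloxy)benzyl]-5-methoxybenzoate, via benzylzinc chloride 10 (not isolated)
Conditions: 9, Zn dust, LiCl, THF, rt; then 8, Pd(OAc)2 (cat.), SPhos (cat.), THF, 50 °C
Reagents that add atoms: none
Why: LiCl-promoted zinc insertion into the benzylic chloride, then twofold Negishi sp2–sp3 coupling; the ester is tolerated and speeds oxidative addition, SPhos handles doubly ortho-substituted bromides, and a benzyl group has no β-hydrogen to eliminate.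

Step 6
Reactants: 11 methyl 3-(benzyloxy)-2,6-bis[4-(benzyloxy)benzyl]-5-methoxybenzoate
Product: 12 {3-(benzyloxy)-2,6-bis[4-(benzyloxy)benzyl]-5-methoxyphenyl}methanol
Conditions: LiAlH4, THF, 0 °C to reflux
Reagents that add atoms: none
Why: Hydride reduction of the ester to the primary alcohol; LiAlH4 reduces 2,6-disubstituted benzoates that resist milder hydrides, and aryl benzyl ethers are inert.

Step 7
Reactants: 12 {3-(benzyloxy)-2,6-bis[4-(benzyloxy)benzyl]-5-methoxyphenyl}methanol
Product: 13 1-(benzyloxy)-2,4-bis[4-(benzyloxy)benzyl]-3-(bromomethyl)-5-methoxybenzene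
Conditions: CBr4, PPh3, CH2Cl2, 0 °C
Reagents that add atoms: carbon tetrabromide, BrC(Br)(Br)Br
Why: Appel reaction; neutral conditions convert the benzylic alcohol to the bromide without touching the ethers.

Step 8
Reactants: 14 1-[4-(benzyloxy)phenyl]-2-bromoethan-1-one
Product: 15 1-[4-(benzyloxy)phenyl]-2-(phenylsulfonyl)ethan-1-one
Conditions: PhSO2Na, EtOH, reflux
Reagents that add atoms: sodium benzenesulfinate, [Na+].[O-]S(=O)c1ccccc1
Why: SN2 S-alkylation of the sulfinate by the phenacyl bromide, the usual preparation of β-keto sulfones.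

Step 9
Reactants: 15 1-[4-(benzyloxy)phenyl]-2-(phenylsulfonyl)ethan-1-one (1.3 equiv); 13 1-(benzyloxy)-2,4-bis[4-(benzyloxy)benzyl]-3-(bromomethyl)-5-methoxybenzene
Product: 16 rac-1-[4-(benzyloxy)phenyl]-3-{3-(benzyloxy)-2,6-bis[4-(benzyloxy)benzyl]-5-methoxyphenyl}-2-(phenylsulfonyl)propan-1-one
Conditions: K2CO3, DMF, rt
Reagents that add atoms: none
Why: C-alkylation of the β-keto sulfone carbanion with a benzylic bromide; excess 15 and the bulk of 13 should hold it at monoalkylation, and the new stereocentre is racemic.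

Step 10
Reactants: 16 rac-1-[4-(benzyloxy)phenyl]-3-{3-(benzyloxy)-2,6-bis[4-(benzyloxy)benzyl]-5-methoxyphenyl}-2-(phenylsulfonyl)propan-1-one; 5 4-(benzyloxy)-2-bromo-6-(trimethylsilyl)phenyl trifluoromethanesulfonate (1.5–2 equiv)
Product: 19 rac-{4-(benzyloxy)-2-bromo-6-[2-{3-(benzyloxy)-2,6-bis[4-(benzyloxy)benzyl]-5-methoxyphenyl}-1-(phenylsulfonyl)ethyl]phenyl}[4-(benzyloxy)phenyl]methanone, via aryne 17 (not isolated), via benzocyclobutenoxide 18 (not isolated)
Conditions: CsF (4 equiv), MeCN/THF, 60 °C, slow addition of 5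
Reagents that add atoms: none
Why: Fluoride removes the silyl group of 5 and triflate leaves to give aryne 17, while CsF also deprotonates keto sulfone 16; the overall event is a formal insertion of the aryne into the C–C σ-bond between the sulfonyl-bearing carbon and the carbonyl, the closest known reactions being the acyl-alkylation of arynes by β-keto esters and its β-keto sulfone variant. The enolate carbon should add to the aryne carbon remote from bromine, because the C–Br bond beside the triple bond distorts the aryne so that this carbon is the more electrophilic one and the developing aryl anion lies next to the inductively stabilising bromine; this outweighs the weak opposite bias of the distant benzyloxy group and is reinforced by the bulk of the nucleophile. The aryl anion then closes on the ketone three atoms away (4-exo-trig) to benzocyclobutenoxide 18, the only ring formed, which reopens by C–C fragmentation to the sulfonyl-stabilised benzylic carbanion and so hands the 4-(benzyloxy)benzoyl group to the ring carbon next to bromine; protonation gives 19. The step needs C- rather than O-arylation of the enolate, and capture of the ortho-bromoaryl anion by the carbonyl before it is protonated or expels bromide; the soft sulfonyl-stabilised carbon nucleophile and the intramolecular four-centre capture should secure both. The sulfone carbon is the only new stereocentre, it forms racemic without control and is erased at step 12, and no ring of the target is closed here.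

Step 11
Reactants: 19 rac-{4-(benzyloxy)-2-bromo-6-[2-{3-(benzyloxy)-2,6-bis[4-(benzyloxy)benzyl]-5-methoxyphenyl}-1-(phenylsulfonyl)ethyl]phenyl}[4-(benzyloxy)phenyl]methanone
Product: 20 rac-5-(benzyloxy)-2-[4-(benzyloxy)benzyl]-1-bromo-3-[2-{3-(benzyloxy)-2,6-bis[4-(benzyloxy)benzyl]-5-methoxyphenyl}-1-(phenylsulfonyl)ethyl]benzene
Conditions: Et3SiH (5 equiv), TFA/CH2Cl2 (1:4), 0 °C to rt
Reagents that add atoms: none
Why: Ionic hydrogenation of a diaryl ketone; protonation and hydride transfer give the carbinol, which ionises to a benzhydryl cation stabilised by two para-alkoxyaryl rings and takes a second hydride, while sulfone, aryl bromide and aryl benzyl ethers should survive.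

Step 12
Reactants: 20 rac-5-(benzyloxy)-2-[4-(benzyloxy)benzyl]-1-bromo-3-[2-{3-(benzyloxy)-2,6-bis[4-(benzyloxy)benzyl]-5-methoxyphenyl}-1-(phenylsulfonyl)ethyl]benzene
Product: 21 5-(benzyloxy)-2-[4-(benzyloxy)benzyl]-1-bromo-3-[2-{3-(benzyloxy)-2,6-bis[4-(benzyloxy)benzyl]-5-methoxyphenyl}ethyl]benzene
Conditions: Mg turnings (activated), MeOH/THF, 50 °C
Reagents that add atoms: none
Why: Reductive desulfonylation by single-electron transfer from magnesium; the sulfone radical anion fragments to sulfinate and a benzylic radical/anion that methanol protonates, benzyl ethers are inert, and any loss of the aryl bromine here would be harmless because step 13 removes it anyway.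

Step 13
Reactants: 21 5-(benzyloxy)-2-[4-(benzyloxy)benzyl]-1-bromo-3-[2-{3-(benzyloxy)-2,6-bis[4-(benzyloxy)benzyl]-5-methoxyphenyl}ethyl]benzene
Product: 22 3-{2-[5-hydroxy-2-(4-hydroxybenzyl)phenyl]ethyl}-2,4-bis(4-hydroxybenzyl)-5-methoxyphenol (CNP0147493.0)
Conditions: H2 (1 atm), 10% Pd/C, NaOAc, THF/MeOH, rt
Reagents that add atoms: none
Why: Catalytic hydrogenolysis should cleave the five benzylic C–O bonds and the aryl C–Br bond in one operation (acetate buffers the HBr), while the diarylmethane and bibenzyl C–C bonds and the aryl methyl ether are untouched.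

**Compound list**

1 | 4-(benzyloxy)phenol | Oc1ccc(OCc2ccccc2)cc1 | starting material
2 | 4-(benzyloxy)-2,6-dibromophenol | Oc1c(Br)cc(OCc2ccccc2)cc1Br | intermediate
3 | [4-(benzyloxy)-2,6-dibromophenoxy]trimethylsilane | C[Si](C)(C)Oc1c(Br)cc(OCc2ccccc2)cc1Br | intermediate (not isolated)
4 | lithium 4-(benzyloxy)-2-bromo-6-(trimethylsilyl)phenolate | [Li+].[O-]c1c(Br)cc(OCc2ccccc2)cc1[Si](C)(C)C | intermediate (not isolated)
5 | 4-(benzyloxy)-2-bromo-6-(trimethylsilyl)phenyl trifluoromethanesulfonate | C[Si](C)(C)c1cc(OCc2ccccc2)cc(Br)c1OS(=O)(=O)C(F)(F)F | intermediate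
6 | methyl 3-hydroxy-5-methoxybenzoate | COC(=O)c1cc(O)cc(OC)c1 | starting material
7 | methyl 3-(benzyloxy)-5-methoxybenzoate | COC(=O)c1cc(OC)cc(OCc2ccccc2)c1 | intermediate
8 | methyl 3-(benzyloxy)-2,6-dibromo-5-methoxybenzoate | COC(=O)c1c(Br)c(OC)cc(OCc2ccccc2)c1Br | intermediate
9 | 4-(benzyloxy)benzyl chloride | ClCc1ccc(OCc2ccccc2)cc1 | starting material
10 | [4-(benzyloxy)benzyl]zinc chloride | Cl[Zn]Cc1ccc(OCc2ccccc2)cc1 | intermediate (not isolated)
11 | methyl 3-(benzyloxy)-2,6-bis[4-(benzyloxy)benzyl]-5-methoxybenzoate | COC(=O)c1c(Cc2ccc(OCc3ccccc3)cc2)c(OC)cc(OCc2ccccc2)c1Cc1ccc(OCc2ccccc2)cc1 | intermediate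
12 | {3-(benzyloxy)-2,6-bis[4-(benzyloxy)benzyl]-5-methoxyphenyl}methanol | OCc1c(Cc2ccc(OCc3ccccc3)cc2)c(OC)cc(OCc2ccccc2)c1Cc1ccc(OCc2ccccc2)cc1 | intermediate
13 | 1-(benzyloxy)-2,4-bis[4-(benzyloxy)benzyl]-3-(bromomethyl)-5-methoxybenzene | BrCc1c(Cc2ccc(OCc3ccccc3)cc2)c(OC)cc(OCc2ccccc2)c1Cc1ccc(OCc2ccccc2)cc1 | intermediate
14 | 1-[4-(benzyloxy)phenyl]-2-bromoethan-1-one | O=C(CBr)c1ccc(OCc2ccccc2)cc1 | starting material
15 | 1-[4-(benzyloxy)phenyl]-2-(phenylsulfonyl)ethan-1-one | O=C(CS(=O)(=O)c1ccccc1)c1ccc(OCc2ccccc2)cc1 | intermediate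
16 | rac-1-[4-(benzyloxy)phenyl]-3-{3-(benzyloxy)-2,6-bis[4-(benzyloxy)benzyl]-5-methoxyphenyl}-2-(phenylsulfonyl)propan-1-one (racemic) | O=C(c1ccc(OCc2ccccc2)cc1)C(Cc1c(Cc2ccc(OCc3ccccc3)cc2)c(OC)cc(OCc2ccccc2)c1Cc1ccc(OCc2ccccc2)cc1)S(=O)(=O)c1ccccc1 | intermediate
17 | 5-(benzyloxy)-3-bromobenzyne (5-(benzyloxy)-3-bromo-1,2-didehydrobenzene) | BrC1=CC(OCc2ccccc2)=CC#C1 | intermediate (not isolated)
18 | caesium 3-(benzyloxy)-7-[4-(benzyloxy)phenyl]-5-bromo-8-{3-(benzyloxy)-2,6-bis[4-(benzyloxy)benzyl]-5-methoxybenzyl}-8-(phenylsulfonyl)bicyclo[4.2.0]octa-1,3,5-trien-7-olate (diastereomer mixture) | [Cs+].[O-]C1(c2ccc(OCc3ccccc3)cc2)c2c(Br)cc(OCc3ccccc3)cc2C1(Cc4c(Cc5ccc(OCc6ccccc6)cc5)c(OC)cc(OCc5ccccc5)c4Cc4ccc(OCc5ccccc5)cc4)S(=O)(=O)c1ccccc1 | intermediate (not isolated)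
19 | rac-{4-(benzyloxy)-2-bromo-6-[2-{3-(benzyloxy)-2,6-bis[4-(benzyloxy)benzyl]-5-methoxyphenyl}-1-(phenylsulfonyl)ethyl]phenyl}[4-(benzyloxy)phenyl]methanone (racemic) | O=C(c1ccc(OCc2ccccc2)cc1)c1c(Br)cc(OCc2ccccc2)cc1C(Cc1c(Cc2ccc(OCc3ccccc3)cc2)c(OC)cc(OCc2ccccc2)c1Cc1ccc(OCc2ccccc2)cc1)S(=O)(=O)c1ccccc1 | intermediate
20 | rac-5-(benzyloxy)-2-[4-(benzyloxy)benzyl]-1-bromo-3-[2-{3-(benzyloxy)-2,6-bis[4-(benzyloxy)benzyl]-5-methoxyphenyl}-1-(phenylsulfonyl)ethyl]benzene (racemic) | Brc1cc(OCc2ccccc2)cc(C(Cc2c(Cc3ccc(OCc4ccccc4)cc3)c(OC)cc(OCc3ccccc3)c2Cc2ccc(OCc3ccccc3)cc2)S(=O)(=O)c2ccccc2)c1Cc1ccc(OCc2ccccc2)cc1 | intermediate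
21 | 5-(benzyloxy)-2-[4-(benzyloxy)benzyl]-1-bromo-3-[2-{3-(benzyloxy)-2,6-bis[4-(benzyloxy)benzyl]-5-methoxyphenyl}ethyl]benzene | Brc1cc(OCc2ccccc2)cc(CCc2c(Cc3ccc(OCc4ccccc4)cc3)c(OC)cc(OCc3ccccc3)c2Cc2ccc(OCc3ccccc3)cc2)c1Cc1ccc(OCc2ccccc2)cc1 | intermediate
22 | 3-{2-[5-hydroxy-2-(4-hydroxybenzyl)phenyl]ethyl}-2,4-bis(4-hydroxybenzyl)-5-methoxyphenol (no stereocentre) | COc1cc(O)c(Cc2ccc(O)cc2)c(CCc2cc(O)ccc2Cc2ccc(O)cc2)c1Cc1ccc(O)cc1 | target

**Totals**

Total step count: 13.
Longest linear sequence: 10 steps (6 → 7 → 8 → 11 → 12 → 13 → 16 → 19 → 20 → 21 → 22; steps 3–7 and 9–13).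

**Steps most likely to fail**

Step 10. The fully substituted, bulky enolate of 16 may add to the aryne too slowly, so that aryne self-consumption, O-arylation, or arylation without acyl transfer (protonation of the aryl anion, or loss of bromide from it) takes over. The fallback sets out from 15 (with 5 and 13) and comes back to the route at 19. The unbranched keto sulfone 15, the simplest substrate class for this insertion, is inserted first: CsF, MeCN, 60 °C with 5 should give, by way of aryne 17 and caesium 3-(benzyloxy)-7-[4-(benzyloxy)phenyl]-5-bromo-8-(phenylsulfonyl)bicyclo[4.2.0]octa-1,3,5-trien-7-olate F1, the ketone [4-(benzyloxy)-2-bromo-6-(phenylsulfonylmethyl)phenyl][4-(benzyloxy)phenyl]methanone F2. Its sulfonyl-activated benzylic CH2 is then deprotonated (NaH, DMF, 0 °C) and alkylated with bromide 13 to give 19. The two halves are then united at the CH–CH2 bond of the bridge by sulfone alkylation instead of at the aryl–CH bond.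

Step 11. Hydride delivery to the carbonyl carbon, shielded by bromine and the branched chain and deactivated by two para-alkoxyaryl rings, may stall while the acid cleaves or shifts benzyl ethers. The fallback sets out from 19 and comes back to the route at 22. LiAlH4 (THF, 0 °C) should reduce the ketone to {4-(benzyloxy)-2-bromo-6-[2-{3-(benzyloxy)-2,6-bis[4-(benzyloxy)benzyl]-5-methoxyphenyl}-1-(phenylsulfonyl)ethyl]phenyl}[4-(benzyloxy)phenyl]methanol F3 (diastereomer mixture). Mg in MeOH/THF then removes the sulfonyl group to give rac-{4-(benzyloxy)-2-bromo-6-[2-{3-(benzyloxy)-2,6-bis[4-(benzyloxy)benzyl]-5-methoxyphenyl}ethyl]phenyl}[4-(benzyloxy)phenyl]methanol F4. The final hydrogenation (H2, Pd/C, THF/MeOH, AcOH) then cleaves the doubly benzylic C–OH bond together with the five benzyl ethers and the C–Br bond, giving 22 without any acid-mediated hydride step.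

Step 5. The second coupling, at a bromide flanked by ester and ether, may be slow, so that protodebromination and homocoupling of the benzylzinc reagent consume the material. The fallback sets out from 7 and comes back to the route at 11; it makes no new compound (F0). Ester 7 is benzylated twice in a Friedel–Crafts reaction with 4-(benzyloxy)benzyl alcohol (2.2 equiv) and catalytic Sc(OTf)3 in MeNO2/CH2Cl2, the way the plant is thought to attach these groups. The benzylic cation should enter para to each ether oxygen, the same two positions that bromine takes in step 4. Regiocontrol (attack between the two oxygens) is the weak point of this alternative.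

Further compounds
F1 | step 10 | caesium 3-(benzyloxy)-7-[4-(benzyloxy)phenyl]-5-bromo-8-(phenylsulfonyl)bicyclo[4.2.0]octa-1,3,5-trien-7-olate | [Cs+].[O-]C1(c2ccc(OCc3ccccc3)cc2)c2c(Br)cc(OCc3ccccc3)cc2C1S(=O)(=O)c1ccccc1
F2 | step 10 | [4-(benzyloxy)-2-bromo-6-(phenylsulfonylmethyl)phenyl][4-(benzyloxy)phenyl]methanone | O=C(c1ccc(OCc2ccccc2)cc1)c1c(Br)cc(OCc2ccccc2)cc1CS(=O)(=O)c1ccccc1
F3 | step 11 | {4-(benzyloxy)-2-bromo-6-[2-{3-(benzyloxy)-2,6-bis[4-(benzyloxy)benzyl]-5-methoxyphenyl}-1-(phenylsulfonyl)ethyl]phenyl}[4-(benzyloxy)phenyl]methanol (diastereomer mixture) | OC(c1ccc(OCc2ccccc2)cc1)c1c(Br)cc(OCc2ccccc2)cc1C(Cc1c(Cc2ccc(OCc3ccccc3)cc2)c(OC)cc(OCc2ccccc2)c1Cc1ccc(OCc2ccccc2)cc1)S(=O)(=O)c1ccccc1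
F4 | step 11 | rac-{4-(benzyloxy)-2-bromo-6-[2-{3-(benzyloxy)-2,6-bis[4-(benzyloxy)benzyl]-5-methoxyphenyl}ethyl]phenyl}[4-(benzyloxy)phenyl]methanol | OC(c1ccc(OCc2ccccc2)cc1)c1c(Br)cc(OCc2ccccc2)cc1CCc1c(Cc2ccc(OCc3ccccc3)cc2)c(OC)cc(OCc2ccccc2)c1Cc1ccc(OCc2ccccc2)cc1
F0 | step 5 | none | none
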